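I cannot get a rate constant for the target from these runs, since the first chain carrier is never seen. But two steps take that carrier, and dividing their rates removes it and time.

| flask | substrate | partner | transfer agent | initiator | remark | time |
|---|---|---|---|---|---|---|
| Monday's | 0.045 M | 0.80 equiv | 0.010 M | 1 mol% | run made earlier |  |
| Tuesday's | 0.31 M | 0.80 equiv | 0.010 M | 1 mol% | run made earlier |  |
| ash | 0.15 M | 0.800 equiv | 0.0100 M | 1 mol% |  | 12 min |
| birch | 0.030 M | 0.800 equiv | 0.0100 M | 1 mol% |  | 12 min |
| cedar | 0.10 M | 0.800 equiv | 0.0100 M | 1 mol% |  | 12 min |
| alder | 0.20 M | 0.800 equiv | 0.0100 M | 1 mol% |  | 12 min |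

| Monday's: time / min | Monday's: target / % | Tuesday's: time / min | Tuesday's: target / % |
|---|---|---|---|
| 1.00 | 1 | 0.833 | 11 |
| 1.50 | 8 | 2.50 | 26 |
| 2.50 | 1 | 4.00 | 36 |
| 4.00 | 5 | 6.00 | 40 |
| 8.00 | 5 | 10.0 | 51 |
| 12.0 | 7 | 12.0 | 53 |

(scatter of a reading: 2 percentage points)

- percentages count the substrate that a species holds: one ended chains counts as two
- the analysis behind the earlier runs scatters by 2 percentage points, standard deviation
- candidate steps: 2 idle radical -> ended radicals; 2 first chain carrier -> ended chains; transfer agent + first chain carrier -> side product + idle radical; substrate + initiating radical -> capped initiator + first chain carrier; initiator -> 2 initiating radical; target <-> isomer of the product; substrate + second chain carrier -> released group + first chain carrier; partner + first chain carrier -> target + second chain carrier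

1. the flasks by amount of target, in percent of the substrate charged, highest first, at 12 min (ash / birch / cedar / alder)
2. the same order at 1.5 h (ash / birch / cedar / alder)
3. the amount of target, in percent of the substrate charged of the flask you put first, at 12 min
4. the amount of target, in percent of the substrate charged of the flask you put last, at 12 min

Partner takes the carrier at a rate proportional to partner, and transfer agent takes it at a rate proportional to transfer agent. So the logarithm of the fraction of partner left, divided by the logarithm of the fraction of transfer agent left, is a constant: the selectivity factor.

I need the transfer agent used, so I assume each initiator gives two radicals, each ending on transfer agent, and I let the whole initiator charge go by 12.0 min. That is my own rough assumption. Monday's last reading, 7%, carries a scatter of 2 percentage points, so I divide Tuesday's. I also count the partner used as target alone, a second rough assumption of mine, since isomer of the product holds used partner as well, so my figure for the partner left is too high. On these assumptions Tuesday's flask keeps an estimated 38.0% of the transfer agent against 33.8% of the partner, and my rough estimate of the selectivity factor is 1.12.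

Initiator scales with substrate, so transfer agent falls further in the richer flask. Alder comes to 34.9% and birch to 5.37%. Time is absent from the ratio, so I expect the order to stand at 1.5 h.

The forecast reads alder > ash > cedar > birch at 12 min and alder > ash > cedar > birch at 1.5 h, with alder 35% (29% to 41%) and birch 4.5% (2.5% to 7.5%). It speaks of “the excess over linear coming from transfer-agent depletion at high loading”. My birch figure is higher, though inside that range.

The flask gives alder > ash > cedar > birch at 12 min and alder > ash > cedar > birch at 1.5 h, with alder 38.7% and birch 6.80%.

    2 idle radical → ended radicals (k = 3.00 × 10⁶ L mol⁻¹ s⁻¹)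
    2 first chain carrier → ended chains (k = 8.60 × 10⁸ L mol⁻¹ s⁻¹)
    transfer agent + first chain carrier → side product + idle radical (kL = 7.30 × 10⁶ L mol⁻¹ s⁻¹)
    substrate + initiating radical → capped initiator + first chain carrier (k = 7.90 × 10⁶ L mol⁻¹ s⁻¹)
    initiator → 2 initiating radical (k = 0.00220 s⁻¹)
    target ⇌ isomer of the product (K = 0.140, k = 9.00 × 10⁻⁴ s⁻¹)
    substrate + second chain carrier → released group + first chain carrier (k = 3.00 × 10⁵ L mol⁻¹ s⁻¹)
    partner + first chain carrier → target + second chain carrier (k = 1.50 × 10⁷ L mol⁻¹ s⁻¹)

Alder keeps 45.6% of its partner and 68.2% of its transfer agent, a ratio of 2.05, above my 1.12, with 20.5% of the initiator still standing. Capture by transfer agent is the main reason for birch's low target: without that step birch reaches 70.2%. Birch's neighbour, charged with 0.025 M of transfer agent, keeps 96.1% of partner and 98.1% of transfer agent, a ratio of 2.07, and gives 2.76% of target.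

All runs are calculated for substances that don't exist, and the scatter is random.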